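The readings were generated by integration for substances that don't exist, noise included.

**The vessel.** A closed, stirred flask takes substrate and coupling partner and makes target, and the new flasks differ in the temperature they stand at.

| flask | substrate | coupling partner | temperature | remark | time |
|---|---|---|---|---|---|
| south | 0.70 M | 0.65 M | −5 °C | run made earlier |  |
| east | 1.1 M | 0.65 M | 15 °C | run made earlier |  |
| Wednesday's | 0.50 M | 0.650 M | 0 °C |  | 30 h |
| Friday's | 0.50 M | 0.650 M |  | at 0 °C until 20 h, from then on at 30 °C | 30 h |
| Saturday's | 0.50 M | 0.650 M | 15 °C |  | 30 h |
| Tuesday's | 0.50 M | 0.650 M | 30 °C |  | 30 h |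

| run | time / h | target / % | substrate / % |
|---|---|---|---|
| south | 6.00 | 29 | 40 |
| south | 12.0 | 32 | 42 |
| south | 20.0 | 30 | 37 |
| south | 25.0 | 27 | 44 |
| east | 3.00 | 9 | 69 |
| east | 6.00 | 10 | 72 |
| east | 10.0 | 1 | 71 |
| east | 12.0 | 0 | 73 |

(standard deviation of a reading: 1.5 percentage points)

- which flask leads in amount of target, in percent of the substrate charged ("all alike" within 1.5 percentage points) (Wednesday's / Friday's / Saturday's / Tuesday's / all alike)
- how much target is there at the end, in percent of the substrate charged: Wednesday's
- how much target is there at the end, in percent of the substrate charged: Friday's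
- how much target is there at the end, in percent of the substrate charged: Saturday's
- how much target is there at the end, in percent of the substrate charged: Tuesday's



**Two times.** In the south run substrate stands near 40% from 6.00 h onward, and in the east run near 69% from 3.00 h. Substrate remains in both, so the concentration that has fallen should be the coupling partner's, though no reading shows it. The net gain of target therefore ends early in both runs, and two times are left to compare: the standing time of 30 h, and how long target lasts afterwards.

**Reading survival.** In the south run target falls from 32% at 12.0 h to 27% at 25.0 h, which reads as 76.5 h for a factor of e. In the east run it falls from 10% at 6.00 h to 1% at 10.0 h, which reads as 1.74 h. Both are rough, given the scatter. Taking the loss as pseudo-first-order and going a quarter of the way between their logarithms gives 29.7 h at 0 °C: the survival time of target, the time in which standing target falls by a factor of e.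

**My reckoning.** Carried on from the south reading of 32% at 12.0 h, Wednesday's target at 30 h comes by this estimate to 17.5%. Saturday's flask stands far longer than the survival time read in the east run at the same temperature, at 17.2 such times. Friday's warm 10.0 h stand at 30 °C, counted from the same south reading with the east value read at 15 °C, leaves 0.101% by this estimate.

**The forecast.** It names Wednesday's as leader, with 18%, against 2% for Friday's, 1% for Saturday's and 0% for Tuesday's, holding that “warm flasks should end near zero”. Its Wednesday's figure comes from a fitted over-reaction scheme, not from this survival time.

**The result.** Wednesday's leads with 14.8%, against 0% for Friday's, 0.0526% for Saturday's and 0% for Tuesday's, so the forecast stands.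

    coupling partner → decomposed reagent (k = 2.72 × 10⁻⁵ s⁻¹, Ea = 84.0 kJ mol⁻¹)
    substrate + 2 coupling partner → side product (k = 0.00414 L² mol⁻² s⁻¹, Ea = 61.0 kJ mol⁻¹)
    substrate + coupling partner ⇌ target (K = 26.0 L mol⁻¹, k = 0.00126 L mol⁻¹ s⁻¹, Ea = 47.0 kJ mol⁻¹, ΔH = −41.0 kJ mol⁻¹)
    (constants at 0 °C)

**Longer standing.** Wednesday's flask holds 22.5% target at 15.0 h, and the survival time of 29.7 h carries that to 13.6% at 30.0 h, where the flask holds 14.8%, while its substrate climbs from 32.3% to 37.7%. Wednesday's flask read at 2.0 d is the neighbour: the same survival time carries 14.8% down to 8.08%, and that flask holds 9.91%.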